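The readings are simulated on assumed constants, noise included.

Substrate, target and over-reaction product add up to the substrate charged at any moment, since the catalyst charge of 0.10 mM is far smaller than the 0.10 M of substrate. What a reading lacks of the total is therefore over-reaction product.

all flasks: substrate 0.10 M
- larch: reagent 0.075 M; free catalyst 0.10 mM (in portions, 3); temperature 2 °C; run made earlier; portions every 15 s
- ash: reagent 0.30 M; free catalyst 0.10 mM (in portions, 3); temperature 30 °C; run made earlier; portions every 15 s
- cedar: reagent 0.15 M; free catalyst 0.20 mM (in portions, 3); temperature 2 °C; run made earlier; portions every 15 s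
- Wednesday's: reagent 0.150 M; free catalyst 0.10 mM (in portions, 3); temperature 40 °C; the portions of free catalyst follow each other after 15 s, the first at the start; time 12 min
- Monday's: reagent 0.150 M; free catalyst 0.10 mM (in portions, 3); temperature 35 °C; the portions of free catalyst follow each other after 15 s, the first at the start; time 12 min
- Sunday's: reagent 0.150 M; free catalyst 0.10 mM (in portions, 3); temperature 0 °C; the portions of free catalyst follow each other after 15 s, the first at the start; time 12 min
- Tuesday's: reagent 0.150 M; free catalyst 0.10 mM (in portions, 3); temperature 20 °C; the portions of free catalyst follow each other after 15 s, the first at the start; time 12 min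
- Friday's: reagent 0.150 M; free catalyst 0.10 mM (in portions, 3); temperature −10 °C; the portions of free catalyst follow each other after 15 s, the first at the start; time 12 min

| run | time / min | target / % | substrate / % |
|---|---|---|---|
| larch | 1.00 | 2.5 | 97.0 |
| larch | 2.50 | 8.8 | 91.3 |
| larch | 5.00 | 17.0 | 83.3 |
| larch | 8.00 | 24.9 | 74.0 |
| larch | 10.0 | 29.6 | 69.8 |
| larch | 15.0 | 38.9 | 59.8 |
| larch | 20.0 | 45.7 | 51.6 |
| ash | 0.250 | 4.1 | 95.7 |
| ash | 0.667 | 14.8 | 84.1 |
| ash | 1.33 | 27.5 | 68.3 |
| ash | 2.00 | 33.8 | 56.6 |
| ash | 2.50 | 36.9 | 49.8 |
| ash | 4.00 | 39.1 | 34.3 |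
| ash | 5.00 | 38.5 | 26.2 |
| cedar | 1.50 | 14.7 | 84.6 |
| cedar | 5.00 | 44.9 | 54.0 |
| cedar | 8.00 | 60.5 | 37.1 |
| cedar | 12.0 | 74.2 | 21.9 |
| cedar | 20.0 | 85.7 | 8.0 |

(readings scatter by 0.3 percentage points)

- what was read earlier has a scatter of 0.3 percentage points, one standard deviation
- steps under discussion: substrate + free catalyst -> catalyst intermediate A; reagent + catalyst intermediate A <-> catalyst intermediate B; catalyst intermediate B <-> free catalyst + target; target -> over-reaction product

1. ranking by amount of target, in percent of the substrate charged, from high to low, at 12 min (Wednesday's / Monday's / Sunday's / Tuesday's / Friday's)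
2. the same order at 2.5 min (Wednesday's / Monday's / Sunday's / Tuesday's / Friday's)
3. the amount of target, in percent of the substrate charged of the flask you put first, at 12 min
4. the amount of target, in percent of the substrate charged of the flask you put last, at 12 min

The lack should grow in proportion to the target standing, so its growth divided by the mean target and the time gives a rate constant. In the ash run the lack grows from 13.3% to 35.3% between 2.50 min and 5.00 min, over a mean target of 37.7%, which gives 0.233 min⁻¹. The same reckoning on the cedar run, from 5.00 min to 20.0 min, gives 0.00531 min⁻¹. With the logarithm taken as straight in temperature, the estimate for Tuesday's flask at 20 °C is 0.0604 min⁻¹. Its inverse, 16.5 min, is the target's life, the mean time a target lasts before over-reaction.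

Substrate falls in a pseudo-first-order way, at 0.0637 min⁻¹ from cedar scaled to this catalyst charge, and at 0.261 min⁻¹ in ash. The same line gives 0.158 min⁻¹ for Tuesday's, which may lean high, as c(reagent) in ash is 0.30 M against 0.150 M. By 12 min about 84.9% has reacted, and that is the ceiling for target. Had all of it become target at the start, it would have lived the whole time, leaving the floor of 41.1%. A falling feed with this life tightens the estimate to 54.1%. Wednesday's, with an estimated life of 1.11 min, passes about 10.8 lives in that time, so it belongs at the bottom.

The forecast gives Tuesday's > Sunday's > Friday's > Monday's > Wednesday's at 12 min and Monday's > Tuesday's > Wednesday's > Sunday's > Friday's at 2.5 min, with 50% on top, “a broad maximum”, and 0.4% last. Its top lies inside the bracket and lower than the tightened figure.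

The flasks give Tuesday's > Sunday's > Friday's > Monday's > Wednesday's at 12 min and Tuesday's > Monday's > Wednesday's > Sunday's > Friday's at 2.5 min, with 49.6% on top and 1.14% last.

    substrate + free catalyst → catalyst intermediate A (k = 87.0 L mol⁻¹ s⁻¹, Ea = 37.0 kJ mol⁻¹)
    reagent + catalyst intermediate A ⇌ catalyst intermediate B (K = 16.0 L mol⁻¹, k = 41.0 L mol⁻¹ s⁻¹, Ea = 43.0 kJ mol⁻¹, ΔH = −4.00 kJ mol⁻¹)
    catalyst intermediate B ⇌ free catalyst + target (K = 0.0410 M, k = 90.0 s⁻¹, Ea = 69.0 kJ mol⁻¹, ΔH = −40.0 kJ mol⁻¹)
    target → over-reaction product (k = 0.00110 s⁻¹, Ea = 92.0 kJ mol⁻¹)
    (constants at 20 °C)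

Wednesday's target life is far shorter than 12 min. The flask ends with 1.14% target and 98.7% over-reaction product, while the same flask without that step holds 84.0% target, so over-reaction is the main reason for its last place. Tuesday's target life, estimated at 16.5 min, is 15.2 min by the constants, and that flask holds 31.4% over-reaction product. A repeat of Wednesday's at 25 °C ends with 34.9% target and 52.0% over-reaction product.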